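## Retrosynthetic overview

1. The C5–vinyl bond is cut last: Heck coupling of bromolactone 12 with 2-methoxy-4-vinylphenol 13.
2. The lactone ring of 12 is closed by an acid-driven N→O acyl transfer in 11, which also expels the directing amine; all MOM groups fall in the same step.
3. Key bond C4–aryl: enantioselective β-C–H palladation of amide 7 gives a chiral palladium homoenolate (C4 as the nucleophile), which is arylated by the aryl iodide 9 (the electrophile).
4. Amide 7 comes from lactone 4 (5-bromoresorcinol + acrylic acid), opened with amine 5 and MOM-protected.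
5. Ring order: the lactone ring is made in step 1, opened in step 2 to carry the directing group, and re-closed in step 6; both arenes are bought.

The target's single stereocentre (C4) is (R).

Assumption: the (R)-enantiomer of 3,3′-difluoro-1,1′-bi-2-naphthol is taken to give the (R) centre in step 5; if a test run shows the opposite sense, its (S)-enantiomer is used under the same conditions.

## Route

Step 1
Reactants: 1 5-bromobenzene-1,3-diol; 2 acrylic acid
Product: 4 5-bromo-7-hydroxychroman-2-one, via hydroxy acid 3 (not isolated)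
Conditions: 2 (1.5 equiv), Amberlyst-15, toluene, 110 °C, Dean–Stark
Reagents that add atoms: none
Why: Acid-catalysed Friedel–Crafts conjugate addition (hydroarylation) of acrylic acid at the ring carbon para to one hydroxyl and ortho to bromine, the usual site of electrophilic attack in 5-substituted resorcinols, followed by spontaneous lactonisation of 3; no stereocentre is formed.

Step 2
Reactants: 4 5-bromo-7-hydroxychroman-2-one; 5 2-(pyridin-2-yl)propan-2-amine
Product: 6 3-(2-bromo-4,6-dihydroxyphenyl)-N-[2-(pyridin-2-yl)propan-2-yl]propanamide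
Conditions: 5 (1.3 equiv), AlMe3 (2.6 equiv), toluene, 0 → 60 °C; aq. KNaC4H4O6 work-up
Reagents that add atoms: none
Why: Weinreb-type aminolysis, in which the dimethylaluminium amide of 5 opens the activated aryl lactone irreversibly and so overcomes the low nucleophilicity of the α-tertiary amine; no stereocentre is formed.

Step 3
Reactants: 6 3-(2-bromo-4,6-dihydroxyphenyl)-N-[2-(pyridin-2-yl)propan-2-yl]propanamide
Product: 7 3-[2-bromo-4,6-bis(methoxymethoxy)phenyl]-N-[2-(pyridin-2-yl)propan-2-yl]propanamide
Conditions: MOMCl (2.5 equiv), i-Pr2NEt (3 equiv), CH2Cl2, 0 → 25 °C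
Reagents that add atoms: chloromethyl methyl ether (MOMCl), COCCl
Why: Williamson-type O-alkylation of both phenols under amine base, which leaves the hindered secondary amide N–H alone and caps the ortho phenol so that it cannot re-lactonise before the key step.

Step 4
Reactants: 8 4-iodo-2-methoxyphenol
Product: 9 4-iodo-2-methoxy-1-(methoxymethoxy)benzene
Conditions: MOMCl (1.2 equiv), i-Pr2NEt (1.5 equiv), CH2Cl2, 0 → 25 °C
Reagents that add atoms: chloromethyl methyl ether (MOMCl), COCCl
Why: Williamson-type O-alkylation of the phenol, which keeps the free hydroxyl from binding palladium or silver in step 5.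

Step 5
Reactants: 7 3-[2-bromo-4,6-bis(methoxymethoxy)phenyl]-N-[2-(pyridin-2-yl)propan-2-yl]propanamide; 9 4-iodo-2-methoxy-1-(methoxymethoxy)benzene
Product: 10 (R)-3-[2-bromo-4,6-bis(methoxymethoxy)phenyl]-3-[3-methoxy-4-(methoxymethoxy)phenyl]-N-[2-(pyridin-2-yl)propan-2-yl]propanamide
Conditions: 9 (2.5 equiv), PdCl2(MeCN)2 (10 mol %), (R)-3,3′-difluoro-1,1′-bi-2-naphthol (20 mol %), AgOAc (2 equiv), t-AmOH, 80 °C, N2
Reagents that add atoms: none
Why: Auxiliary-directed enantioselective β-methylene C–H arylation, in which a concerted metalation–deprotonation steered by the chiral binaphthol gives a five-membered palladacycle (a chiral palladium homoenolate) that adds the aryl iodide to reach tetravalent palladium and then forms the C–C bond by reductive elimination with retention, so the C–H cleavage sets the (R) centre directly, while both ortho positions of the bromoarene are blocked and the aryl bromide is inert in this phosphine-free divalent/tetravalent palladium cycle.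

Step 6
Reactants: 10 (R)-3-[2-bromo-4,6-bis(methoxymethoxy)phenyl]-3-[3-methoxy-4-(methoxymethoxy)phenyl]-N-[2-(pyridin-2-yl)propan-2-yl]propanamide
Product: 12 (R)-5-bromo-7-hydroxy-4-(4-hydroxy-3-methoxyphenyl)chroman-2-one, via triphenol amide 11 (not isolated)
Conditions: HCl (1.25 M in MeOH), 25 °C; evaporate; AcOH/toluene (1:4), 70 °C
Reagents that add atoms: none
Why: Acidic acetal cleavage frees the three phenols (formaldehyde is trapped by methanol), and the ortho phenol then attacks the amide in a trimethyl-lock-type N→O acyl transfer driven by protonation of the departing amine, while the mild acid avoids ionisation of the diarylmethine so the C4 centre is untouched.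

Step 7
Reactants: 12 (R)-5-bromo-7-hydroxy-4-(4-hydroxy-3-methoxyphenyl)chroman-2-one; 13 2-methoxy-4-vinylphenol
Product: 14 (R)-7-hydroxy-4-(4-hydroxy-3-methoxyphenyl)-5-[(E)-2-(4-hydroxy-3-methoxyphenyl)ethenyl]chroman-2-one (target)
Conditions: 13 (2 equiv), Pd2(dba)3 (2.5 mol %), [HP(t-Bu)3]BF4 (10 mol %), Cy2NMe (3 equiv), BHT (cat.), 1,4-dioxane, 80 °C
Reagents that add atoms: none
Why: Mizoroki–Heck reaction, in which oxidative addition of the hindered aryl bromide to zerovalent palladium bearing P(t-Bu)3, syn-insertion of the styrene and syn-β-hydride elimination give the (E)-stilbene, while the amine base at 80 °C leaves the lactone and the non-acidic C4–H centre unchanged.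

## Compound list

1 | 5-bromobenzene-1,3-diol (5-bromoresorcinol) | Oc1cc(O)cc(Br)c1 | starting material
2 | acrylic acid | C=CC(=O)O | starting material
3 | 3-(2-bromo-4,6-dihydroxyphenyl)propanoic acid (hydroxy acid, not isolated) | OC(=O)CCc1c(O)cc(O)cc1Br | intermediate
4 | 5-bromo-7-hydroxychroman-2-one | O=C1CCc2c(Br)cc(O)cc2O1 | intermediate
5 | 2-(pyridin-2-yl)propan-2-amine | CC(C)(N)c1ccccn1 | starting material
6 | 3-(2-bromo-4,6-dihydroxyphenyl)-N-[2-(pyridin-2-yl)propan-2-yl]propanamide | O=C(CCc1c(O)cc(O)cc1Br)NC(C)(C)c1ccccn1 | intermediate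
7 | 3-[2-bromo-4,6-bis(methoxymethoxy)phenyl]-N-[2-(pyridin-2-yl)propan-2-yl]propanamide | O=C(CCc1c(OCOC)cc(OCOC)cc1Br)NC(C)(C)c1ccccn1 | intermediate
8 | 4-iodo-2-methoxyphenol | COc1cc(I)ccc1O | starting material
9 | 4-iodo-2-methoxy-1-(methoxymethoxy)benzene | COCOc1ccc(I)cc1OC | intermediate
10 | (R)-3-[2-bromo-4,6-bis(methoxymethoxy)phenyl]-3-[3-methoxy-4-(methoxymethoxy)phenyl]-N-[2-(pyridin-2-yl)propan-2-yl]propanamide | Brc1cc(OCOC)cc(OCOC)c1[C@@H](c1ccc(OCOC)c(OC)c1)CC(=O)NC(C)(C)c1ccccn1 | intermediate
11 | (R)-3-(2-bromo-4,6-dihydroxyphenyl)-3-(4-hydroxy-3-methoxyphenyl)-N-[2-(pyridin-2-yl)propan-2-yl]propanamide (triphenol amide, not isolated) | Brc1cc(O)cc(O)c1[C@@H](c1ccc(O)c(OC)c1)CC(=O)NC(C)(C)c1ccccn1 | intermediate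
12 | (R)-5-bromo-7-hydroxy-4-(4-hydroxy-3-methoxyphenyl)chroman-2-one | Brc1cc(O)cc2c1[C@@H](c1ccc(O)c(OC)c1)CC(=O)O2 | intermediate
13 | 2-methoxy-4-vinylphenol | C=Cc1ccc(O)c(OC)c1 | starting material
14 | (R)-7-hydroxy-4-(4-hydroxy-3-methoxyphenyl)-5-[(E)-2-(4-hydroxy-3-methoxyphenyl)ethenyl]chroman-2-one | COc1cc(/C=C/c2cc(O)cc3c2[C@@H](c2ccc(O)c(OC)c2)CC(=O)O3)ccc1O | target

## Step count and risks

Total steps: 7. Longest linear sequence: 6 (steps 1, 2, 3, 5, 6, 7); step 4 is a one-step side branch.

The three steps most likely to fail: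

**Step 5** (the benzylic methylene sits next to a 2,6-disubstituted arene, so C–H palladation, reductive elimination or the enantioselectivity may suffer). The fallback uses a boron homoenolate in place of the palladium one. It sets out from 1 and returns to the route at 12, using 9 on the way. Pechmann-type condensation of 1 with ethyl propiolate (ZnCl2, 100 °C) gives 5-bromo-7-hydroxy-2H-chromen-2-one F1. MOMCl and i-Pr2NEt give 5-bromo-7-(methoxymethoxy)-2H-chromen-2-one F2. Asymmetric conjugate borylation (CuCl, NaOt-Bu, a Josiphos-type ligand of the enantiomer that gives the (S) product, B2pin2, MeOH, THF) gives (S)-5-bromo-7-(methoxymethoxy)-4-(4,4,5,5-tetramethyl-1,3,2-dioxaborolan-2-yl)chroman-2-one F3. Its Suzuki–Miyaura coupling with 9 (Pd2(dba)3, PPh3, Ag2O, DME, 80 °C), expected to go with retention for a non-chelated benzylic pinacol boronate, gives (R)-5-bromo-4-[3-methoxy-4-(methoxymethoxy)phenyl]-7-(methoxymethoxy)chroman-2-one F4. HCl in MeOH at 25 °C then gives 12.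

**Step 7** (a hindered aryl bromide flanked by the diarylmethine, three free phenols, and a vinylphenol that polymerises easily). The fallback reverses the roles of the Heck partners. It sets out from 12 and returns at 14. Stille vinylation of 12 (tributyl(vinyl)stannane, Pd(PPh3)4, toluene, 100 °C) gives (R)-5-ethenyl-7-hydroxy-4-(4-hydroxy-3-methoxyphenyl)chroman-2-one F5. This styrene is then coupled with the unhindered iodide 8 (Pd(OAc)2, Et3N, DMF, 80 °C) to give 14.

**Step 1** (attack between the two hydroxyls would give the 7-bromo-5-hydroxy isomer; the brominated ring is also deactivated, and acrylic acid may polymerise). The fallback fixes the regiochemistry at an aldehyde, where isomers are easy to separate. It sets out from 1 and returns at 4. Vilsmeier–Haack formylation of 1 (POCl3, DMF, MeCN, 0 °C; then H2O) gives 2-bromo-4,6-dihydroxybenzaldehyde F6. One-pot Knoevenagel condensation, transfer hydrogenation and lactonisation–decarboxylation with Meldrum's acid in HCO2H–Et3N at 100 °C then gives 4.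

## Further compounds

F1 | step 5 | 5-bromo-7-hydroxy-2H-chromen-2-one | O=c1ccc2c(Br)cc(O)cc2o1
F2 | step 5 | 5-bromo-7-(methoxymethoxy)-2H-chromen-2-one | O=c1ccc2c(Br)cc(OCOC)cc2o1
F3 | step 5 | (S)-5-bromo-7-(methoxymethoxy)-4-(4,4,5,5-tetramethyl-1,3,2-dioxaborolan-2-yl)chroman-2-one | Brc1cc(OCOC)cc2c1[C@@H](B1OC(C)(C)C(C)(C)O1)CC(=O)O2
F4 | step 5 | (R)-5-bromo-4-[3-methoxy-4-(methoxymethoxy)phenyl]-7-(methoxymethoxy)chroman-2-one | Brc1cc(OCOC)cc2c1[C@@H](c1ccc(OCOC)c(OC)c1)CC(=O)O2
F5 | step 7 | (R)-5-ethenyl-7-hydroxy-4-(4-hydroxy-3-methoxyphenyl)chroman-2-one | C=Cc1cc(O)cc2c1[C@@H](c1ccc(O)c(OC)c1)CC(=O)O2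
F6 | step 1 | 2-bromo-4,6-dihydroxybenzaldehyde | O=Cc1c(O)cc(O)cc1Br
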